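**Retrosynthetic overview**
- The plan rests on ring C: its O1–C2 bond must come from the oxygen on C8a (the one beside the C8 1-arylethyl group), the C5 oxygen must stay out of the closure, and C3 must end up bearing a heteroatom.
- Target 22 ⇐ global debenzylation ⇐ C5 mesylate hydrolysis ⇐ copper-catalysed C3–O coupling of 3-iodoflavone 19.
- 19 ⇐ ICl-induced demethylative 6-endo-dig closure of ortho-methoxyaryl ynone 17. Ring C is the only ring made; rings A, B and the side-chain arene are bought.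
- 17 ⇐ acetylide addition and oxidation on salicylaldehyde mesylate 13 ⇐ ortho-formylation of phenol 10. The two methoxy groups of 10 are equivalent, so acylation next to the phenol followed by closure through the adjacent methoxy group can only give the 8-substituted skeleton.
- 10 ⇐ asymmetric hydrogenation of 1,1-diarylethene 8 ⇐ benzophenone 6 ⇐ aldehyde 1 plus the Grignard reagent from bromide 3.

Key step: step 11

Assumption: the sense of induction in step 5 is assigned by analogy and cannot be predicted with certainty; the ligand antipode that delivers the (R)-methine is the one to be used, and (S)-tBu-PHOX stands for it. Alcohol 16 is carried as a mixture of epimers at the carbinol carbon.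

**Step 1**
Reactants: 1 4-hydroxy-2,6-dimethoxybenzaldehyde
Product: 2 2,6-dimethoxy-4-(triisopropylsilyloxy)benzaldehyde
Conditions: TIPSCl, imidazole, DMF, rt
Reagents that add atoms: triisopropylsilyl chloride, CC(C)[Si](Cl)(C(C)C)C(C)C
Why: Silylation of an acidic para-formyl phenol; the TIPS ether should survive Grignard reagents and mild acid and can later be removed with fluoride without touching a benzyl ether.

**Step 2**
Reactants: 2 2,6-dimethoxy-4-(triisopropylsilyloxy)benzaldehyde; 3 1-(benzyloxy)-4-bromobenzene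
Product: 5 (4-benzyloxyphenyl)[2,6-dimethoxy-4-(triisopropylsilyloxy)phenyl]methanol (racemic), via aryl Grignard reagent 4 (not isolated)
Conditions: 3, Mg, cat. I2, THF, 40 °C; then 2, THF, 0 °C → rt; aq. NH4Cl
Reagents that add atoms: none
Why: Grignard addition to an aromatic aldehyde; the carbinol centre forms without control and is destroyed in step 3.

**Step 3**
Reactants: 5 (4-benzyloxyphenyl)[2,6-dimethoxy-4-(triisopropylsilyloxy)phenyl]methanol
Product: 6 (4-benzyloxyphenyl)[2,6-dimethoxy-4-(triisopropylsilyloxy)phenyl]methanone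
Conditions: Dess–Martin periodinane, CH2Cl2, rt
Reagents that add atoms: none
Why: Dess–Martin oxidation of an electron-rich diarylmethanol to the benzophenone under near-neutral conditions that spare the silyl and benzyl ethers.

**Step 4**
Reactants: 6 (4-benzyloxyphenyl)[2,6-dimethoxy-4-(triisopropylsilyloxy)phenyl]methanone
Product: 8 1-(4-benzyloxyphenyl)-1-[2,6-dimethoxy-4-(triisopropylsilyloxy)phenyl]ethene, via tertiary carbinol 7 (not isolated)
Conditions: MeMgBr, THF, 0 → 45 °C; aq. NH4Cl; then cat. p-TsOH·H2O, toluene, rt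
Reagents that add atoms: methylmagnesium bromide, C[Mg]Br
Why: Grignard addition to a non-enolisable diaryl ketone gives a doubly benzylic tertiary alcohol that should lose water by acid-catalysed E1 dehydration, and only the terminal alkene can form.

**Step 5**
Reactants: 8 1-(4-benzyloxyphenyl)-1-[2,6-dimethoxy-4-(triisopropylsilyloxy)phenyl]ethene
Product: 9 {4-[(1R)-1-(4-benzyloxyphenyl)ethyl]-3,5-dimethoxyphenoxy}triisopropylsilane
Conditions: [Ir(cod)((S)-tBu-PHOX)]BArF (2 mol%; BArF = B[3,5-(CF3)2C6H3]4), H2 (5 bar), CH2Cl2, rt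
Reagents that add atoms: none
Why: Iridium N,P-catalysed asymmetric hydrogenation of a 1,1-diarylethene; the 2,6-dimethoxyaryl ring is forced perpendicular to the alkene while the 4-benzyloxyphenyl ring stays coplanar, so the chiral pocket can tell the two faces apart and deliver hydrogen to the face giving the (R)-methine, and the homogeneous catalyst should leave the benzyl and silyl ethers alone.

**Step 6**
Reactants: 9 {4-[(1R)-1-(4-benzyloxyphenyl)ethyl]-3,5-dimethoxyphenoxy}triisopropylsilane
Product: 10 4-[(1R)-1-(4-benzyloxyphenyl)ethyl]-3,5-dimethoxyphenol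
Conditions: TBAF, THF, 0 °C
Reagents that add atoms: none
Why: Fluoride cleavage of an aryl silyl ether, orthogonal to the benzyl ether and without effect on the methine centre.

**Step 7**
Reactants: 10 4-[(1R)-1-(4-benzyloxyphenyl)ethyl]-3,5-dimethoxyphenol
Product: 12 3-[(1R)-1-(4-benzyloxyphenyl)ethyl]-6-hydroxy-2,4-dimethoxybenzaldehyde, via hydroxymethyl phenol 11 (not isolated)
Conditions: MgCl2, Et3N, (CH2O)n, MeCN, reflux; aq. HCl work-up
Reagents that add atoms: paraformaldehyde (formaldehyde), C=O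
Why: Casnati–Skattebøl ortho-formylation, in which the magnesium phenoxide delivers formaldehyde to the ortho carbon and a second formaldehyde oxidises the resulting benzylic alkoxide by hydride transfer; the two ortho positions are equivalent and the benzyloxyphenyl ring, not being a phenol, should not react.

**Step 8**
Reactants: 12 3-[(1R)-1-(4-benzyloxyphenyl)ethyl]-6-hydroxy-2,4-dimethoxybenzaldehyde
Product: 13 4-[(1R)-1-(4-benzyloxyphenyl)ethyl]-2-formyl-3,5-dimethoxyphenyl methanesulfonate
Conditions: MsCl, Et3N, CH2Cl2, 0 °C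
Reagents that add atoms: methanesulfonyl chloride, CS(=O)(=O)Cl
Why: O-Sulfonylation of the salicylaldehyde phenol turns the future C5 oxygen into a non-nucleophilic, ICl-stable sulfonate; the mild amine base should not trigger condensation of the mesyl methyl group with the aldehyde.

**Step 9**
Reactants: 13 4-[(1R)-1-(4-benzyloxyphenyl)ethyl]-2-formyl-3,5-dimethoxyphenyl methanesulfonate; 14 4-ethynylanisole
Product: 16 4-[(1R)-1-(4-benzyloxyphenyl)ethyl]-2-[1-hydroxy-3-(4-methoxyphenyl)prop-2-yn-1-yl]-3,5-dimethoxyphenyl methanesulfonate (mixture of carbinol epimers), via lithium acetylide 15 (not isolated)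
Conditions: 14, n-BuLi, THF, −78 °C; then 13, −78 °C; AcOH quench at −78 °C
Reagents that add atoms: none
Why: 1,2-Addition of a slim lithium acetylide to the hindered aldehyde at −78 °C should outrun deprotonation of the mesylate, and the cold acidic quench prevents sulfonyl transfer to the new alkoxide, whose uncontrolled configuration is erased in step 10.

**Step 10**
Reactants: 16 4-[(1R)-1-(4-benzyloxyphenyl)ethyl]-2-[1-hydroxy-3-(4-methoxyphenyl)prop-2-yn-1-yl]-3,5-dimethoxyphenyl methanesulfonate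
Product: 17 4-[(1R)-1-(4-benzyloxyphenyl)ethyl]-3,5-dimethoxy-2-[3-(4-methoxyphenyl)propynoyl]phenyl methanesulfonate
Conditions: Dess–Martin periodinane, CH2Cl2, 0 °C → rt
Reagents that add atoms: none
Why: Dess–Martin oxidation of a benzylic propargylic alcohol to the ynone; no nucleophile or base is present that could add to the triple bond.

**Step 11**
Reactants: 17 4-[(1R)-1-(4-benzyloxyphenyl)ethyl]-3,5-dimethoxy-2-[3-(4-methoxyphenyl)propynoyl]phenyl methanesulfonate
Product: 19 8-[(1R)-1-(4-benzyloxyphenyl)ethyl]-3-iodo-5-mesyloxy-7-methoxy-2-(4-methoxyphenyl)-4H-chromen-4-one, via methyloxonium chloride 18 (not isolated)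
Conditions: ICl (1.1 equiv), CH2Cl2, −78 °C, dark; aq. Na2S2O3
Reagents that add atoms: iodine monochloride, ICl
Why: ICl transfers iodonium to the triple bond, and because the 4-methoxyphenyl group stabilises positive charge on the β-carbon, the ortho methoxy oxygen attacks there anti to iodine, forming O1–C2 and C3–I and giving oxonium chloride 18, which chloride demethylates by SN2 attack on the methyl group with loss of chloromethane. The closest known reaction is the ICl-induced cyclisation of 2-methoxyaryl alkynyl ketones to 3-iodochromones. Ring C closes in the 6-endo-dig mode; 5-exo closure to an aurone-type product is disfavoured by the polarisation of the ynone. No stereocentre is formed and the diarylmethine centre is not involved. The step needs the right oxygen to close and the alkyne to react ahead of the electron-rich arenes: the C5 oxygen is a sulfonate and the only ether oxygen ortho to the ketone is the one beside the side chain, so only the 8-substituted flavone can form. Low temperature and a near-stoichiometric charge of ICl should keep iodination of C6–H and of the benzyloxyphenyl ring from competing.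

**Step 12**
Reactants: 19 8-[(1R)-1-(4-benzyloxyphenyl)ethyl]-3-iodo-5-mesyloxy-7-methoxy-2-(4-methoxyphenyl)-4H-chromen-4-one
Product: 20 3-benzyloxy-8-[(1R)-1-(4-benzyloxyphenyl)ethyl]-5-mesyloxy-7-methoxy-2-(4-methoxyphenyl)-4H-chromen-4-one
Conditions: CuI (10 mol%), 3,4,7,8-tetramethyl-1,10-phenanthroline (20 mol%), Cs2CO3, BnOH, toluene, 80 °C
Reagents that add atoms: benzyl alcohol, OCc1ccccc1
Why: Ullmann-type copper-catalysed C–O coupling of an sp2 iodide with a primary alcohol, helped by the adjacent carbonyl group; it avoids hot hydroxide on the ring-opening-prone iodoflavone and installs the C3 oxygen as a benzyl ether that leaves in the final hydrogenolysis.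

**Step 13**
Reactants: 20 3-benzyloxy-8-[(1R)-1-(4-benzyloxyphenyl)ethyl]-5-mesyloxy-7-methoxy-2-(4-methoxyphenyl)-4H-chromen-4-one
Product: 21 3-benzyloxy-8-[(1R)-1-(4-benzyloxyphenyl)ethyl]-5-hydroxy-7-methoxy-2-(4-methoxyphenyl)-4H-chromen-4-one
Conditions: LiOH·H2O, THF/H2O, 50 °C; then 1 M HCl
Reagents that add atoms: none
Why: Hydroxide cleaves the aryl sulfonate at sulfur, releasing a phenoxide that is a good leaving group because it is peri to the carbonyl; the alcohol-free medium avoids forming an alkyl mesylate that could re-alkylate O5, and the C5 phenoxide then deactivates the pyranone towards ring opening.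

**Step 14**
Reactants: 21 3-benzyloxy-8-[(1R)-1-(4-benzyloxyphenyl)ethyl]-5-hydroxy-7-methoxy-2-(4-methoxyphenyl)-4H-chromen-4-one
Product: 22 3,5-dihydroxy-8-[(1R)-1-(4-hydroxyphenyl)ethyl]-7-methoxy-2-(4-methoxyphenyl)-4H-chromen-4-one (CNP0223021.1)
Conditions: H2 (1 atm), 10% Pd/C, EtOAc/MeOH, rt
Reagents that add atoms: none
Why: Hydrogenolysis of both benzyl ethers in one operation; the flavonol double bond and the methyl ethers are stable under these conditions and the methine centre is untouched.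

**Compound list**
1 | 4-hydroxy-2,6-dimethoxybenzaldehyde | COc1cc(O)cc(OC)c1C=O | starting material
2 | 2,6-dimethoxy-4-(triisopropylsilyloxy)benzaldehyde | COc1cc(O[Si](C(C)C)(C(C)C)C(C)C)cc(OC)c1C=O | intermediate
3 | 1-(benzyloxy)-4-bromobenzene | Brc1ccc(OCc2ccccc2)cc1 | starting material
4 | 4-(benzyloxy)phenylmagnesium bromide | Br[Mg]c1ccc(OCc2ccccc2)cc1 | intermediate
5 | (4-benzyloxyphenyl)[2,6-dimethoxy-4-(triisopropylsilyloxy)phenyl]methanol, racemic | COc1cc(O[Si](C(C)C)(C(C)C)C(C)C)cc(OC)c1C(O)c1ccc(OCc2ccccc2)cc1 | intermediate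
6 | (4-benzyloxyphenyl)[2,6-dimethoxy-4-(triisopropylsilyloxy)phenyl]methanone | COc1cc(O[Si](C(C)C)(C(C)C)C(C)C)cc(OC)c1C(=O)c1ccc(OCc2ccccc2)cc1 | intermediate
7 | 1-(4-benzyloxyphenyl)-1-[2,6-dimethoxy-4-(triisopropylsilyloxy)phenyl]ethanol, racemic | COc1cc(O[Si](C(C)C)(C(C)C)C(C)C)cc(OC)c1C(C)(O)c1ccc(OCc2ccccc2)cc1 | intermediate
8 | 1-(4-benzyloxyphenyl)-1-[2,6-dimethoxy-4-(triisopropylsilyloxy)phenyl]ethene | COc1cc(O[Si](C(C)C)(C(C)C)C(C)C)cc(OC)c1C(=C)c1ccc(OCc2ccccc2)cc1 | intermediate
9 | {4-[(1R)-1-(4-benzyloxyphenyl)ethyl]-3,5-dimethoxyphenoxy}triisopropylsilane | COc1cc(O[Si](C(C)C)(C(C)C)C(C)C)cc(OC)c1[C@H](C)c1ccc(OCc2ccccc2)cc1 | intermediate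
10 | 4-[(1R)-1-(4-benzyloxyphenyl)ethyl]-3,5-dimethoxyphenol | COc1cc(O)cc(OC)c1[C@H](C)c1ccc(OCc2ccccc2)cc1 | intermediate
11 | 4-[(1R)-1-(4-benzyloxyphenyl)ethyl]-2-(hydroxymethyl)-3,5-dimethoxyphenol | COc1cc(O)c(CO)c(OC)c1[C@H](C)c1ccc(OCc2ccccc2)cc1 | intermediate
12 | 3-[(1R)-1-(4-benzyloxyphenyl)ethyl]-6-hydroxy-2,4-dimethoxybenzaldehyde | COc1cc(O)c(C=O)c(OC)c1[C@H](C)c1ccc(OCc2ccccc2)cc1 | intermediate
13 | 4-[(1R)-1-(4-benzyloxyphenyl)ethyl]-2-formyl-3,5-dimethoxyphenyl methanesulfonate | COc1cc(OS(C)(=O)=O)c(C=O)c(OC)c1[C@H](C)c1ccc(OCc2ccccc2)cc1 | intermediate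
14 | 4-ethynylanisole | C#Cc1ccc(OC)cc1 | starting material
15 | lithium (4-methoxyphenyl)acetylide | [Li]C#Cc1ccc(OC)cc1 | intermediate
16 | 4-[(1R)-1-(4-benzyloxyphenyl)ethyl]-2-[1-hydroxy-3-(4-methoxyphenyl)prop-2-yn-1-yl]-3,5-dimethoxyphenyl methanesulfonate, carbinol epimers | COc1ccc(C#CC(O)c2c(OS(C)(=O)=O)cc(OC)c([C@H](C)c3ccc(OCc4ccccc4)cc3)c2OC)cc1 | intermediate
17 | 4-[(1R)-1-(4-benzyloxyphenyl)ethyl]-3,5-dimethoxy-2-[3-(4-methoxyphenyl)propynoyl]phenyl methanesulfonate | COc1ccc(C#CC(=O)c2c(OS(C)(=O)=O)cc(OC)c([C@H](C)c3ccc(OCc4ccccc4)cc3)c2OC)cc1 | intermediate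
18 | 8-[(1R)-1-(4-benzyloxyphenyl)ethyl]-3-iodo-5-mesyloxy-7-methoxy-2-(4-methoxyphenyl)-1-methyl-4-oxo-4H-chromen-1-ium chloride | COc1ccc(cc1)C1=C(I)C(=O)c2c(OS(C)(=O)=O)cc(OC)c([C@H](C)c3ccc(OCc4ccccc4)cc3)c2[O+]1C.[Cl-] | intermediate
19 | 8-[(1R)-1-(4-benzyloxyphenyl)ethyl]-3-iodo-5-mesyloxy-7-methoxy-2-(4-methoxyphenyl)-4H-chromen-4-one | COc1ccc(-c2oc3c([C@H](C)c4ccc(OCc5ccccc5)cc4)c(OC)cc(OS(C)(=O)=O)c3c(=O)c2I)cc1 | intermediate
20 | 3-benzyloxy-8-[(1R)-1-(4-benzyloxyphenyl)ethyl]-5-mesyloxy-7-methoxy-2-(4-methoxyphenyl)-4H-chromen-4-one | COc1ccc(-c2oc3c([C@H](C)c4ccc(OCc5ccccc5)cc4)c(OC)cc(OS(C)(=O)=O)c3c(=O)c2OCc6ccccc6)cc1 | intermediate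
21 | 3-benzyloxy-8-[(1R)-1-(4-benzyloxyphenyl)ethyl]-5-hydroxy-7-methoxy-2-(4-methoxyphenyl)-4H-chromen-4-one | COc1ccc(-c2oc3c([C@H](C)c4ccc(OCc5ccccc5)cc4)c(OC)cc(O)c3c(=O)c2OCc6ccccc6)cc1 | intermediate
22 | 3,5-dihydroxy-8-[(1R)-1-(4-hydroxyphenyl)ethyl]-7-methoxy-2-(4-methoxyphenyl)-4H-chromen-4-one | COc1ccc(-c2oc3c([C@H](C)c4ccc(O)cc4)c(OC)cc(O)c3c(=O)c2O)cc1 | target

**Step count**
Total: 14 steps. Longest linear sequence: 14 steps (1 → 22); 3 and 14 enter as bought fragments.

**Steps most likely to fail**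

1. Step 11. Electrophilic iodination of C6–H of ring A or of the benzyloxyphenyl ring may outrun the alkyne, or crowding around the methoxy oxygen may slow closure so that ICl merely adds across the triple bond. The fallback closes ring C without electrophilic iodine, through a free phenol, and brings in the C3 oxygen by epoxidation. It sets out from 13 and comes back at 20.
   - MgI2·OEt2 in toluene at 60 °C should remove only the methyl group chelated to the formyl group, giving 4-[(1R)-1-(4-benzyloxyphenyl)ethyl]-2-formyl-3-hydroxy-5-methoxyphenyl methanesulfonate F1.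
   - An excess of acetylide 15 at −78 °C should give the diol 4-[(1R)-1-(4-benzyloxyphenyl)ethyl]-3-hydroxy-2-[1-hydroxy-3-(4-methoxyphenyl)prop-2-yn-1-yl]-5-methoxyphenyl methanesulfonate F2.
   - MnO2 in CH2Cl2 should oxidise it to the ortho-hydroxyaryl ynone F3.
   - Et2NH in EtOH at 50 °C should add to the ynone and let the phenol displace the amine in 6-endo fashion, giving 8-[(1R)-1-(4-benzyloxyphenyl)ethyl]-5-mesyloxy-7-methoxy-2-(4-methoxyphenyl)-4H-chromen-4-one F4.
   - Dimethyldioxirane in acetone/CH2Cl2 at 0 °C should give the 2,3-epoxide F5, which catalytic p-TsOH should open to the 3-hydroxyflavone F6.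
   - BnBr and K2CO3 in DMF convert F6 into 20.

2. Step 12. Benzyl alkoxide may act as a hydride donor at copper and reduce the C–I bond, the mesyl group may be transferred to the alkoxide, or alkoxide addition at C2 may open the pyranone. The fallback replaces direct C–O coupling by borylation and oxidation. It sets out from 19 and comes back at 20.
   - PdCl2(dppf), bis(pinacolato)diboron and KOAc in dioxane at 80 °C should give the 3-(pinacolboryl)flavone F7.
   - NaBO3·4H2O in THF/H2O at rt should oxidise it to the 3-hydroxyflavone F6, the same compound reached in the fallback for step 11.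
   - Benzylation as above gives 20.

3. Step 5. Facial discrimination may be insufficient or of the wrong sense, the two ortho methoxy groups may bind and slow the catalyst, or the acidic iridium hydride may oligomerise the electron-rich alkene. The fallback replaces asymmetric catalysis by resolution. It sets out from 8 and comes back at 10.
   - Hydrogenation with the achiral complex [Ir(cod)(PCy3)(py)]PF6 (H2, CH2Cl2) should give the racemic silyl ether F8.
   - TBAF gives the racemic phenol F9.
   - Preparative chromatography on a chiral stationary phase (supercritical CO2/MeOH) separates the enantiomers and delivers 10.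

**Further compounds**
F1 | step 11 | 4-[(1R)-1-(4-benzyloxyphenyl)ethyl]-2-formyl-3-hydroxy-5-methoxyphenyl methanesulfonate | COc1cc(OS(C)(=O)=O)c(C=O)c(O)c1[C@H](C)c1ccc(OCc2ccccc2)cc1
F2 | step 11 | 4-[(1R)-1-(4-benzyloxyphenyl)ethyl]-3-hydroxy-2-[1-hydroxy-3-(4-methoxyphenyl)prop-2-yn-1-yl]-5-methoxyphenyl methanesulfonate, carbinol epimers | COc1ccc(C#CC(O)c2c(OS(C)(=O)=O)cc(OC)c([C@H](C)c3ccc(OCc4ccccc4)cc3)c2O)cc1
F3 | step 11 | 4-[(1R)-1-(4-benzyloxyphenyl)ethyl]-3-hydroxy-5-methoxy-2-[3-(4-methoxyphenyl)propynoyl]phenyl methanesulfonate | COc1ccc(C#CC(=O)c2c(OS(C)(=O)=O)cc(OC)c([C@H](C)c3ccc(OCc4ccccc4)cc3)c2O)cc1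
F4 | step 11 | 8-[(1R)-1-(4-benzyloxyphenyl)ethyl]-5-mesyloxy-7-methoxy-2-(4-methoxyphenyl)-4H-chromen-4-one | COc1ccc(-c2cc(=O)c3c(OS(C)(=O)=O)cc(OC)c([C@H](C)c4ccc(OCc5ccccc5)cc4)c3o2)cc1
F5 | step 11 | 2,3-epoxide of F4 (2,3-epoxy-2,3-dihydrochromen-4-one), epoxide diastereomers | COc1ccc(cc1)C12OC1C(=O)c1c(OS(C)(=O)=O)cc(OC)c([C@H](C)c3ccc(OCc4ccccc4)cc3)c1O2
F6 | step 11 | 8-[(1R)-1-(4-benzyloxyphenyl)ethyl]-3-hydroxy-5-mesyloxy-7-methoxy-2-(4-methoxyphenyl)-4H-chromen-4-one | COc1ccc(-c2oc3c([C@H](C)c4ccc(OCc5ccccc5)cc4)c(OC)cc(OS(C)(=O)=O)c3c(=O)c2O)cc1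
F7 | step 12 | 8-[(1R)-1-(4-benzyloxyphenyl)ethyl]-5-mesyloxy-7-methoxy-2-(4-methoxyphenyl)-3-(4,4,5,5-tetramethyl-1,3,2-dioxaborolan-2-yl)-4H-chromen-4-one | COc1ccc(-c2oc3c([C@H](C)c4ccc(OCc5ccccc5)cc4)c(OC)cc(OS(C)(=O)=O)c3c(=O)c2B6OC(C)(C)C(C)(C)O6)cc1
F8 | step 5 | {4-[1-(4-benzyloxyphenyl)ethyl]-3,5-dimethoxyphenoxy}triisopropylsilane, racemic | COc1cc(O[Si](C(C)C)(C(C)C)C(C)C)cc(OC)c1C(C)c1ccc(OCc2ccccc2)cc1
F9 | step 5 | 4-[1-(4-benzyloxyphenyl)ethyl]-3,5-dimethoxyphenol, racemic | COc1cc(O)cc(OC)c1C(C)c1ccc(OCc2ccccc2)cc1
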